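The decalin is cut at C8–C8a. Its methyl-bearing fusion carbon C4a is joined through two three-atom arms, C4–C3–C2 in ring A and C5–C6–C7 in ring B, to the two functionalised carbons, so ring A can be taken back to an achiral 4-methyl-4-(3-oxobutyl)cyclohexa-2,5-dienone in which C4a is prochiral. An amine-catalysed intramolecular Michael addition of the methyl-ketone carbon C8 to one of the two enantiotopic enone termini (C8a) closes ring B, fixes C4a and leaves an enone at C2 beside a plain ketone at C7. C8a is later reset to trans, C2 and C7 are elaborated, and the diallylbiphenylol is built on the tertiary ether.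

Key step: step 5

Convention: decalin carbons are numbered as in naphthalene (C2 = future ether carbon, C4a = methyl-bearing fusion carbon, C7 = future side-chain carbon, C8a = fusion CH); β is the face carrying the C4a methyl group, α the opposite face.
Assumption: the sense of induction of the primary-amine catalyst in step 5 cannot be assigned in advance; the quinine-derived amine is written, and its quinidine-derived pseudo-enantiomer is taken instead if the opposite enantiomer of 9 results.

Step 1
Reactants: 1 3-ethoxycyclohex-2-en-1-one; 2 2-(2-bromoethyl)-2-methyl-1,3-dioxolane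
Product: 3 rac-3-ethoxy-6-[2-(2-methyl-1,3-dioxolan-2-yl)ethyl]cyclohex-2-en-1-one
Conditions: LiN(i-Pr)2, THF, −78 °C; then 2, DMPU, −78 °C to rt
Reagents that add atoms: none
Why: Kinetic deprotonation of the vinylogous ester takes place at the α′ carbon C6, and the lithium enolate is alkylated by the primary bromide in an SN2 reaction (first half of a Stork–Danheiser sequence).

Step 2
Reactants: 3 rac-3-ethoxy-6-[2-(2-methyl-1,3-dioxolan-2-yl)ethyl]cyclohex-2-en-1-one
Product: 4 rac-3-ethoxy-6-methyl-6-[2-(2-methyl-1,3-dioxolan-2-yl)ethyl]cyclohex-2-en-1-one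
Conditions: LiN(i-Pr)2, THF, −78 °C; then MeI, −78 to 0 °C
Reagents that add atoms: iodomethane, CI
Why: A second α′-enolate alkylation with the small electrophile MeI builds the quaternary carbon that becomes C4a; it is racemic here and loses its chirality in step 4.

Step 3
Reactants: 4 rac-3-ethoxy-6-methyl-6-[2-(2-methyl-1,3-dioxolan-2-yl)ethyl]cyclohex-2-en-1-one
Product: 7 rac-4-methyl-4-(3-oxobutyl)cyclohex-2-en-1-one, via allylic alcohol 5 (not isolated), via enone ketal 6 (not isolated)
Conditions: LiAlH4, Et2O, 0 °C; then 2 M HCl, THF, rt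
Reagents that add atoms: water, O
Why: Stork–Danheiser transposition: 1,2-reduction of the vinylogous ester, then acid hydrolysis of the enol ether with loss of water relocates the carbonyl, and the same aqueous acid hydrolyses the dioxolane.

Step 4
Reactants: 7 rac-4-methyl-4-(3-oxobutyl)cyclohex-2-en-1-one
Product: 8 4-methyl-4-(3-oxobutyl)cyclohexa-2,5-dien-1-one
Conditions: DDQ, 1,4-dioxane, 100 °C
Reagents that add atoms: none
Why: DDQ dehydrogenation of a 4,4-disubstituted cyclohexenone through its α′-dienol (hydride abstraction from C5) should give the cross-conjugated dienone, which cannot aromatise, while the saturated side-chain ketone enolises too slowly to compete; the product is achiral.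

Step 5
Reactants: 8 4-methyl-4-(3-oxobutyl)cyclohexa-2,5-dien-1-one
Product: 9 (4aR,8aR)-4a-methyl-4a,5,6,8a-tetrahydronaphthalene-2,7(1H,8H)-dione
Conditions: 9-amino-9-deoxy-epi-quinine (20 mol %), CF3CO2H (40 mol %), toluene, rt
Reagents that add atoms: none
Why: The primary amine condenses with the side-chain methyl ketone, the terminal enamine carbon C8 adds in conjugate fashion to the β-carbon C8a of one enone half, and hydrolysis of the iminium ion at C7 frees the catalyst. The closest known reaction type is the amine-catalysed desymmetrising intramolecular Michael addition of carbonyl-tethered 4,4-disubstituted cyclohexadienones. Ring B closes in a 6-exo-trig mode, the acceptor bond C8a=C1 lying outside the new ring. C4a becomes stereogenic because the chiral amine, with its protonated quinuclidine hydrogen-bonded to the dienone carbonyl, selects one of the two enantiotopic β-carbons, whereas C8a follows from the tether, which reaches the planar ring only from its own face and so gives the cis fusion. The step needs the terminal enamine, a single addition and enantio-differentiation: the internal enamine could only close a four-membered ring, the remaining C3=C4 enone is out of reach of C6 and C8, and the third rests on the catalyst.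

Step 6
Reactants: 9 (4aR,8aR)-4a-methyl-4a,5,6,8a-tetrahydronaphthalene-2,7(1H,8H)-dione
Product: 10 (4aR,8aS)-7,7-(ethylenedioxy)-4a-methyl-4a,5,6,7,8,8a-hexahydronaphthalen-2(1H)-one
Conditions: Me3SiOCH2CH2OSiMe3, Me3SiOTf (5 mol %), CH2Cl2, −78 to −40 °C
Reagents that add atoms: 1,2-bis(trimethylsilyloxy)ethane, C[Si](C)(C)OCCO[Si](C)(C)C
Why: Silyl-triflate-catalysed ketalisation is selective for the saturated C7 ketone over the conjugated C2 ketone at low temperature, and the ketal also shuts off retro-Michael opening, which would endanger C4a in the basic steps that follow.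

Step 7
Reactants: 10 (4aR,8aS)-7,7-(ethylenedioxy)-4a-methyl-4a,5,6,7,8,8a-hexahydronaphthalen-2(1H)-one
Product: 12 (4aS)-7,7-(ethylenedioxy)-4a-methyl-5,6,7,8-tetrahydronaphthalen-2(4aH)-one, via trimethylsilyl dienol ether 11 (not isolated)
Conditions: LiN(i-Pr)2, Me3SiCl, THF, −78 °C; then Pd(OAc)2 (1.05 equiv), MeCN, rt
Reagents that add atoms: none
Why: Saegusa–Ito oxidation: C1 is the only enolisable position of the enone, so kinetic silylation gives the 2-silyloxy-1,3-diene, and palladium diacetate then removes C8a–H by β-hydride elimination, which deletes the cis C8a centre.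

Step 8
Reactants: 12 (4aS)-7,7-(ethylenedioxy)-4a-methyl-5,6,7,8-tetrahydronaphthalen-2(4aH)-one
Product: 13 (4aR)-7,7-(ethylenedioxy)-4a-methyl-4,4a,5,6,7,8-hexahydronaphthalen-2(3H)-one
Conditions: H2 (1 atm), ClRh(PPh3)3 (5 mol %), benzene/EtOH, rt
Reagents that add atoms: none
Why: Homogeneous hydrogenation with ClRh(PPh3)3 reduces the disubstituted C3=C4 bond of a cross-conjugated dienone and leaves the trisubstituted C1=C8a bond, as known for steroidal 1,4-dien-3-ones.

Step 9
Reactants: 13 (4aR)-7,7-(ethylenedioxy)-4a-methyl-4,4a,5,6,7,8-hexahydronaphthalen-2(3H)-one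
Product: 14 (4aR,8aR)-7,7-(ethylenedioxy)-4a-methyloctahydronaphthalen-2(1H)-one
Conditions: Li, NH3 (l), THF, t-BuOH (1 equiv), −78 °C; then NH4Cl
Reagents that add atoms: none
Why: Dissolving-metal (Birch-type) reduction of the enone: the β-carbanion at C8a is protonated axially, anti to the C4a methyl group, which should give the trans-fused decalone (8a-H α), and the C2 enolate is protonated on work-up.

Step 10
Reactants: 14 (4aR,8aR)-7,7-(ethylenedioxy)-4a-methyloctahydronaphthalen-2(1H)-one
Product: 15 (2R,4aR,8aR)-7,7-(ethylenedioxy)-4a-methyloctahydro-1H-spiro[naphthalene-2,2′-oxirane]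
Conditions: Me3S(O)I, NaH, DMSO, rt to 50 °C
Reagents that add atoms: trimethylsulfoxonium iodide, C[S+](C)(C)=O.[I-]
Why: Corey–Chaykovsky epoxidation with the sulfoxonium ylide, whose reversible addition places the new C–C bond equatorial and hence the oxygen axial (α) at C2.

Step 11
Reactants: 15 (2R,4aR,8aR)-7,7-(ethylenedioxy)-4a-methyloctahydro-1H-spiro[naphthalene-2,2′-oxirane]
Product: 16 (2R,4aR,8aR)-7,7-(ethylenedioxy)-2,4a-dimethyldecahydronaphthalen-2-ol
Conditions: LiAlH4, THF, 0 °C to rt; NaOH (aq) work-up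
Reagents that add atoms: none
Why: Hydride opens the 1,1-disubstituted epoxide at its CH2 terminus (SN2), which becomes the equatorial methyl group and leaves the axial tertiary alcohol with C2 untouched.

Step 12
Reactants: 17 4-bromo-2-chloro-1-iodobenzene
Product: 19 (4-bromo-2-chlorophenyl)(2,4,6-trimethoxyphenyl)iodonium tosylate, via [hydroxy(tosyloxy)iodo]arene 18 (not isolated)
Conditions: mCPBA, TsOH·H2O, MeCN, 75 °C; then 1,3,5-trimethoxybenzene, rt
Reagents that add atoms: 1,3,5-trimethoxybenzene, COc1cc(OC)cc(OC)c1; p-toluenesulfonic acid monohydrate, Cc1ccc(S(=O)(=O)O)cc1.O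
Why: One-pot diaryliodonium synthesis: the aryl iodide is oxidised at iodine and the resulting trivalent-iodine species arylates the electron-rich trimethoxybenzene by electrophilic aromatic substitution, Br and Cl being untouched.

Step 13
Reactants: 16 (2R,4aR,8aR)-7,7-(ethylenedioxy)-2,4a-dimethyldecahydronaphthalen-2-ol; 19 (4-bromo-2-chlorophenyl)(2,4,6-trimethoxyphenyl)iodonium tosylate
Product: 20 (2R,4aR,8aR)-2-(4-bromo-2-chlorophenoxy)-7,7-(ethylenedioxy)-2,4a-dimethyldecahydronaphthalene
Conditions: NaH, toluene, 60 °C; then 19, rt to 40 °C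
Reagents that add atoms: none
Why: Metal-free O-arylation of a tertiary alkoxide with a diaryliodonium salt (ligand coupling at trivalent iodine): the electron-poor, ortho-substituted aryl group is transferred while the trimethoxyphenyl group stays on iodine, and since the C2–O bond is not broken the configuration at C2 is kept.

Step 14
Reactants: 20 (2R,4aR,8aR)-2-(4-bromo-2-chlorophenoxy)-7,7-(ethylenedioxy)-2,4a-dimethyldecahydronaphthalene
Product: 21 (2R,4aR,8aR)-2-(4-bromo-2-chlorophenoxy)-2,4a-dimethyldecahydronaphthalen-7-one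
Conditions: pyridinium p-toluenesulfonate, acetone/H2O, 55 °C
Reagents that add atoms: water, O
Why: Mild acid-catalysed ketal hydrolysis; the pyridinium salt is too weak an acid to ionise the tertiary alkyl aryl ether.

Step 15
Reactants: 21 (2R,4aR,8aR)-2-(4-bromo-2-chlorophenoxy)-2,4a-dimethyldecahydronaphthalen-7-one
Product: 22 (2R,4aS,8aS)-2-(4-bromo-2-chlorophenoxy)-2,4a-dimethyldecahydronaphthalene-7-carbonitrile (C7 epimers)
Conditions: TosMIC, KOt-Bu, DME, EtOH (2 equiv), 0 to 40 °C
Reagents that add atoms: p-toluenesulfonylmethyl isocyanide, Cc1ccc(S(=O)(=O)C[N+]#[C-])cc1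
Why: Van Leusen reductive cyanation converts the ketone into the nitrile with one new carbon on C7; the epimer mixture at C7 is corrected in step 16.

Step 16
Reactants: 22 (2R,4aS,8aS)-2-(4-bromo-2-chlorophenoxy)-2,4a-dimethyldecahydronaphthalene-7-carbonitrile (C7 epimers)
Product: 25 1-[(2R,4aS,7R,8aS)-2-(4-bromo-2-chlorophenoxy)-2,4a-dimethyldecahydronaphthalen-7-yl]ethan-1-one, via ketimine 23 (not isolated), via 7α-acetyl epimer 24 (not isolated)
Conditions: MeMgBr, toluene/THF, 80 °C; then 1 M HCl, 0 °C to rt; then NaOMe (cat.), MeOH, rt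
Reagents that add atoms: methylmagnesium bromide, C[Mg]Br; water, O
Why: Grignard addition to the nitrile gives the magnesium ketimine, which is hydrolysed to the methyl ketone, and base-mediated enolisation then equilibrates C7 towards the equatorial (β) acetyl isomer, the thermodynamically favoured one; MeMgBr does not exchange with the aryl halides.

Step 17
Reactants: 25 1-[(2R,4aS,7R,8aS)-2-(4-bromo-2-chlorophenoxy)-2,4a-dimethyldecahydronaphthalen-7-yl]ethan-1-one
Product: 26 2-[(2R,4aS,7R,8aS)-2-(4-bromo-2-chlorophenoxy)-2,4a-dimethyldecahydronaphthalen-7-yl]propan-2-ol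
Conditions: MeMgBr, THF, 0 °C; then NH4Cl (aq)
Reagents that add atoms: methylmagnesium bromide, C[Mg]Br
Why: Grignard 1,2-addition to the methyl ketone gives the dimethyl carbinol; no new stereocentre is formed.

Step 18
Reactants: 26 2-[(2R,4aS,7R,8aS)-2-(4-bromo-2-chlorophenoxy)-2,4a-dimethyldecahydronaphthalen-7-yl]propan-2-ol
Product: 27 2-[(2R,4aS,7R,8aS)-2-(4-allyl-2-chlorophenoxy)-2,4a-dimethyldecahydronaphthalen-7-yl]propan-2-ol
Conditions: allylB(pin), Pd(PPh3)4 (5 mol %), CsF, THF, 70 °C
Reagents that add atoms: allylboronic acid pinacol ester, C=CCB1OC(C)(C)C(C)(C)O1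
Why: Suzuki–Miyaura allylation: zerovalent palladium with PPh3 inserts into the C–Br bond and not into the C–Cl bond, and the fluoride-activated allylboronate transfers the allyl group.

Step 19
Reactants: 28 2-allyl-4-bromophenol
Product: 29 2-allyl-4-(4,4,5,5-tetramethyl-1,3,2-dioxaborolan-2-yl)phenol
Conditions: B2pin2, Pd(dppf)Cl2 (3 mol %), KOAc, 1,4-dioxane, 85 °C
Reagents that add atoms: bis(pinacolato)diboron, CC1(C)OB(OC1(C)C)B1OC(C)(C)C(C)(C)O1
Why: Miyaura borylation of the aryl bromide; the free phenol and the allyl group are tolerated with the weak base KOAc.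

Step 20
Reactants: 27 2-[(2R,4aS,7R,8aS)-2-(4-allyl-2-chlorophenoxy)-2,4a-dimethyldecahydronaphthalen-7-yl]propan-2-ol; 29 2-allyl-4-(4,4,5,5-tetramethyl-1,3,2-dioxaborolan-2-yl)phenol
Product: 30 2-[(2R,4aS,7R,8aS)-2-{[3′,5-diallyl-4′-hydroxy-(1,1′-biphenyl)-2-yl]oxy}-2,4a-dimethyldecahydronaphthalen-7-yl]propan-2-ol
Conditions: Pd(OAc)2 (5 mol %), SPhos (10 mol %), K3PO4, toluene/H2O, 90 °C
Reagents that add atoms: none
Why: Suzuki–Miyaura coupling of the hindered, electron-rich aryl chloride, enabled by the bulky electron-rich biarylphosphine, joins the two arene rings; the phenol, the tertiary alcohol and both allyl groups are spectators.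

Compound list
1 | 3-ethoxycyclohex-2-en-1-one | CCOC1=CC(=O)CCC1 | starting material
2 | 2-(2-bromoethyl)-2-methyl-1,3-dioxolane | CC1(CCBr)OCCO1 | starting material
3 | rac-3-ethoxy-6-[2-(2-methyl-1,3-dioxolan-2-yl)ethyl]cyclohex-2-en-1-one | CCOC1=CC(=O)C(CCC2(C)OCCO2)CC1 | intermediate
4 | rac-3-ethoxy-6-methyl-6-[2-(2-methyl-1,3-dioxolan-2-yl)ethyl]cyclohex-2-en-1-one | CCOC1=CC(=O)C(C)(CCC2(C)OCCO2)CC1 | intermediate
5 | 3-ethoxy-6-methyl-6-[2-(2-methyl-1,3-dioxolan-2-yl)ethyl]cyclohex-2-en-1-ol (racemic diastereomer mixture, not isolated) | CCOC1=CC(O)C(C)(CCC2(C)OCCO2)CC1 | intermediate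
6 | rac-4-methyl-4-[2-(2-methyl-1,3-dioxolan-2-yl)ethyl]cyclohex-2-en-1-one (not isolated) | CC1(CCC2(C)C=CC(=O)CC2)OCCO1 | intermediate
7 | rac-4-methyl-4-(3-oxobutyl)cyclohex-2-en-1-one | CC(=O)CCC1(C)C=CC(=O)CC1 | intermediate
8 | 4-methyl-4-(3-oxobutyl)cyclohexa-2,5-dien-1-one (achiral) | CC(=O)CCC1(C)C=CC(=O)C=C1 | intermediate
9 | (4aR,8aR)-4a-methyl-4a,5,6,8a-tetrahydronaphthalene-2,7(1H,8H)-dione; cis-fused, 4a-CH3 β and 8a-H β, C3=C4 enone | O=C1C=C[C@]2(C)CCC(=O)C[C@@H]2C1 | intermediate
10 | (4aR,8aS)-7,7-(ethylenedioxy)-4a-methyl-4a,5,6,7,8,8a-hexahydronaphthalen-2(1H)-one; cis-fused, C3=C4 enone | O=C1C=C[C@]2(C)CCC3(OCCO3)C[C@@H]2C1 | intermediate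
11 | (4aS,8aR)-7,7-(ethylenedioxy)-4a-methyl-2-(trimethylsilyloxy)-4a,5,6,7,8,8a-hexahydronaphthalene; C1=C2 and C3=C4 diene (not isolated) | C[Si](C)(C)OC=1C=C[C@]2(C)CCC3(OCCO3)C[C@@H]2C=1 | intermediate
12 | (4aS)-7,7-(ethylenedioxy)-4a-methyl-5,6,7,8-tetrahydronaphthalen-2(4aH)-one; C1=C8a and C3=C4 dienone | O=C1C=C[C@]2(C)CCC3(OCCO3)CC2=C1 | intermediate
13 | (4aR)-7,7-(ethylenedioxy)-4a-methyl-4,4a,5,6,7,8-hexahydronaphthalen-2(3H)-one; C1=C8a enone | O=C1CC[C@]2(C)CCC3(OCCO3)CC2=C1 | intermediate
14 | (4aR,8aR)-7,7-(ethylenedioxy)-4a-methyloctahydronaphthalen-2(1H)-one; trans-fused, 8a-H α | O=C1CC[C@]2(C)CCC3(OCCO3)C[C@H]2C1 | intermediate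
15 | (2R,4aR,8aR)-7,7-(ethylenedioxy)-4a-methyloctahydro-1H-spiro[naphthalene-2,2′-oxirane]; epoxide O α (axial), CH2 β (equatorial) | O1C[C@]12CC[C@]3(C)CCC4(OCCO4)C[C@H]3C2 | intermediate
16 | (2R,4aR,8aR)-7,7-(ethylenedioxy)-2,4a-dimethyldecahydronaphthalen-2-ol; 2-OH α (axial), 2-CH3 β (equatorial) | O[C@]1(C)CC[C@]2(C)CCC3(OCCO3)C[C@H]2C1 | intermediate
17 | 4-bromo-2-chloro-1-iodobenzene | Clc1cc(Br)ccc1I | starting material
18 | 4-bromo-2-chloro-1-[hydroxy(tosyloxy)iodo]benzene (not isolated) | Cc1ccc(S(=O)(=O)OI(O)c2ccc(Br)cc2Cl)cc1 | intermediate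
19 | (4-bromo-2-chlorophenyl)(2,4,6-trimethoxyphenyl)iodonium tosylate | COc1cc(OC)c([I+]c2ccc(Br)cc2Cl)c(OC)c1.Cc1ccc(S(=O)(=O)[O-])cc1 | intermediate
20 | (2R,4aR,8aR)-2-(4-bromo-2-chlorophenoxy)-7,7-(ethylenedioxy)-2,4a-dimethyldecahydronaphthalene; aryloxy α (axial) | Clc1cc(Br)ccc1O[C@]1(C)CC[C@]2(C)CCC3(OCCO3)C[C@H]2C1 | intermediate
21 | (2R,4aR,8aR)-2-(4-bromo-2-chlorophenoxy)-2,4a-dimethyldecahydronaphthalen-7-one | Clc1cc(Br)ccc1O[C@]1(C)CC[C@]2(C)CCC(=O)C[C@H]2C1 | intermediate
22 | (2R,4aS,8aS)-2-(4-bromo-2-chlorophenoxy)-2,4a-dimethyldecahydronaphthalene-7-carbonitrile, mixture of C7 epimers | Clc1cc(Br)ccc1O[C@]1(C)CC[C@]2(C)CCC(C#N)C[C@H]2C1 | intermediate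
23 | 1-[(2R,4aS,8aS)-2-(4-bromo-2-chlorophenoxy)-2,4a-dimethyldecahydronaphthalen-7-yl]ethan-1-imine, C7 epimers (not isolated) | Clc1cc(Br)ccc1O[C@]1(C)CC[C@]2(C)CCC(C(C)=N)C[C@H]2C1 | intermediate
24 | 1-[(2R,4aS,7S,8aS)-2-(4-bromo-2-chlorophenoxy)-2,4a-dimethyldecahydronaphthalen-7-yl]ethan-1-one; 7α (axial) acetyl epimer (not isolated) | Clc1cc(Br)ccc1O[C@]1(C)CC[C@]2(C)CC[C@H](C(C)=O)C[C@H]2C1 | intermediate
25 | 1-[(2R,4aS,7R,8aS)-2-(4-bromo-2-chlorophenoxy)-2,4a-dimethyldecahydronaphthalen-7-yl]ethan-1-one; 7β (equatorial) acetyl | Clc1cc(Br)ccc1O[C@]1(C)CC[C@]2(C)CC[C@@H](C(C)=O)C[C@H]2C1 | intermediate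
26 | 2-[(2R,4aS,7R,8aS)-2-(4-bromo-2-chlorophenoxy)-2,4a-dimethyldecahydronaphthalen-7-yl]propan-2-ol | Clc1cc(Br)ccc1O[C@]1(C)CC[C@]2(C)CC[C@@H](C(C)(C)O)C[C@H]2C1 | intermediate
27 | 2-[(2R,4aS,7R,8aS)-2-(4-allyl-2-chlorophenoxy)-2,4a-dimethyldecahydronaphthalen-7-yl]propan-2-ol | C=CCc1ccc(O[C@]2(C)CC[C@]3(C)CC[C@@H](C(C)(C)O)C[C@H]3C2)c(Cl)c1 | intermediate
28 | 2-allyl-4-bromophenol | C=CCc1cc(Br)ccc1O | starting material
29 | 2-allyl-4-(4,4,5,5-tetramethyl-1,3,2-dioxaborolan-2-yl)phenol | C=CCc1cc(B2OC(C)(C)C(C)(C)O2)ccc1O | intermediate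
30 | 2-[(2R,4aS,7R,8aS)-2-{[3′,5-diallyl-4′-hydroxy-(1,1′-biphenyl)-2-yl]oxy}-2,4a-dimethyldecahydronaphthalen-7-yl]propan-2-ol (CNP0342687.1); trans-decalin, 2-OAr α (axial), 2-CH3 β, 7-side chain β (equatorial), 8a-H α | C=CCc1ccc(O[C@]2(C)CC[C@]3(C)CC[C@@H](C(C)(C)O)C[C@H]3C2)c(-c2ccc(O)c(CC=C)c2)c1 | target

Total step count: 20. Longest linear sequence: 18 steps (steps 1–11, 13–18 and 20).

Steps most likely to fail

Step 5. The amine may differentiate the two enantiotopic enone halves insufficiently, or an uncatalysed racemic closure may run alongside, so that 9 would form with low enantiomeric purity; slow enamine formation at the methyl ketone is the second concern. Fallback: setting out from 8, the ring is closed without chiral control (pyrrolidine/AcOH, CH2Cl2, rt) to the racemic cis-dione F1, which is resolved by preparative chromatography on a chiral stationary phase (supercritical CO2/MeOH). The (4aR,8aR) fraction is 9, where the route is rejoined. The (4aS,8aS)-enantiomer F2 should be returnable to F1 with an amine base, because the Michael closure is reversible while C7 is a free ketone.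

Step 13. Ligand coupling at the hindered axial alkoxide may be slow, and aryne formation from the iodonium salt or transfer of the wrong aryl ligand may compete. Fallback: setting out from 16, the potassium alkoxide (KN(SiMe3)2, THF, then NMP) is arylated by nucleophilic aromatic substitution on 4-bromo-2-chloro-1-fluorobenzene (60–80 °C), fluoride being displaced ortho to Cl and para to Br. This gives 20 directly, where the route is rejoined, and no compound outside the list arises (F0).

Step 4. The dehydrogenation may be sluggish or unselective: the side chain may be oxidised, or acid formed in the reaction may close 8 prematurely to racemic dione. Fallback: setting out from 4, reduction as in step 3 followed by hydrolysis with dilute aqueous oxalic acid keeps the dioxolane, so that 6 is isolated. Saegusa–Ito oxidation (LiN(i-Pr)2, Me3SiCl, THF, −78 °C; then Pd(OAc)2, MeCN) via the trimethylsilyl dienol ether F3 gives the dienone ketal F4, and pyridinium p-toluenesulfonate in wet acetone returns 8, where the route is rejoined.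

Further compounds
F1 | step 5 | racemic cis-4a-methyl-4a,5,6,8a-tetrahydronaphthalene-2,7(1H,8H)-dione | O=C1C=C[C@]2(C)CCC(=O)C[C@@H]2C1.O=C1C=C[C@@]2(C)CCC(=O)C[C@H]2C1
F2 | step 5 | (4aS,8aS)-4a-methyl-4a,5,6,8a-tetrahydronaphthalene-2,7(1H,8H)-dione | O=C1C=C[C@@]2(C)CCC(=O)C[C@H]2C1
F0 | step 13 | none | none
F3 | step 4 | rac-trimethyl({4-methyl-4-[2-(2-methyl-1,3-dioxolan-2-yl)ethyl]cyclohexa-1,5-dien-1-yl}oxy)silane | C[Si](C)(C)OC1=CCC(C)(CCC2(C)OCCO2)C=C1
F4 | step 4 | 4-methyl-4-[2-(2-methyl-1,3-dioxolan-2-yl)ethyl]cyclohexa-2,5-dien-1-one | CC1(CCC2(C)C=CC(=O)C=C2)OCCO1
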